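**Plan**
- Ring numbering used throughout: O1, C2 (carries the arylethyl chain), C3, C4 (carbinol), C5, C6 (carries the aryl ring). The enabling feature is the 4-oxygenated tetrahydropyran itself: O1 is bonded to C2 and the C4 oxygen sits one carbon beyond C3, so C2 is a latent oxocarbenium carbon and C3–C4 a latent alkene.
- Retrosynthesis: first the phenol protecting groups and the C4 configuration (inversion) are traced back; then one Prins transform cuts the ring bonds C2–C3 and O1–C2 (and the C4–O bond), giving an aryl homoallylic alcohol and a 3-arylpropanal; last, the allyl–carbinol bond of the alcohol is cut back to a benzaldehyde.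
- Forward: the two fragments are made in two steps each; the acid-mediated Prins cyclization joins them and closes the only non-aromatic ring by the C2–C3 bond; Mitsunobu inversion at C4 and one global deprotection finish the route.
- Stereochemistry: C6 comes from a catalytic asymmetric (Keck) allylation. C2 and C4 are set in the Prins chair transition state under control of C6 (all-cis). C4 is then inverted to the axial alcohol by the Mitsunobu reaction.
- All three phenols are carried as tosylates. On the catechol ring they make the carbinol arene electron-poor, which is what keeps the Prins step from racemising.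

Key step: step 5

Remark: 5-hydroxyvanillin (3,4-dihydroxy-5-methoxybenzaldehyde) and dihydroconiferyl alcohol are taken as commercially available; "tosyl" means 4-methylbenzenesulfonyl.

**Step 1**
Reactants: 1 5-hydroxyvanillin (3,4-dihydroxy-5-methoxybenzaldehyde)
Product: 2 3-methoxy-4,5-bis(tosyloxy)benzaldehyde
Conditions: TsCl (2.3 equiv), Et3N, DMAP (cat.), CH2Cl2, 0 °C → rt
Reagents that add atoms: p-toluenesulfonyl chloride Cc1ccc(cc1)S(=O)(=O)Cl
Why: Amine-mediated O-sulfonylation of both phenols should proceed cleanly and installs the electron-withdrawing protecting groups that the key step relies on.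

**Step 2**
Reactants: 2 3-methoxy-4,5-bis(tosyloxy)benzaldehyde
Product: 3 (S)-1-[3-methoxy-4,5-bis(tosyloxy)phenyl]but-3-en-1-ol
Conditions: (S)-BINOL (20 mol %), Ti(OiPr)4 (10 mol %), 4 Å MS, CH2Cl2; then allylSnBu3, −20 °C; aq. NaHCO3
Reagents that add atoms: allyltributylstannane C=CC[Sn](CCCC)(CCCC)CCCC
Why: Keck asymmetric allylation, in which the chiral BINOL–titanium isopropoxide Lewis acid activates the electron-poor aromatic aldehyde and directs allyl transfer to one face; the (S)-BINOL catalyst is expected to give the (S)-carbinol, the future C6, as with other aromatic aldehydes.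

**Step 3**
Reactants: 4 dihydroconiferyl alcohol (3-(4-hydroxy-3-methoxyphenyl)propan-1-ol)
Product: 5 4-(3-hydroxypropyl)-2-methoxyphenyl 4-methylbenzenesulfonate
Conditions: TsCl (1.05 equiv), K2CO3, acetone, rt
Reagents that add atoms: p-toluenesulfonyl chloride Cc1ccc(cc1)S(=O)(=O)Cl
Why: Chemoselective sulfonylation, since K2CO3 deprotonates only the phenol and the phenoxide reacts with TsCl far faster than the neutral primary alcohol.

**Step 4**
Reactants: 5 4-(3-hydroxypropyl)-2-methoxyphenyl 4-methylbenzenesulfonate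
Product: 6 2-methoxy-4-(3-oxopropyl)phenyl 4-methylbenzenesulfonate
Conditions: TEMPO (10 mol %), PhI(OAc)2, CH2Cl2, rt
Reagents that add atoms: none
Why: Oxoammonium-mediated oxidation (TEMPO with PhI(OAc)2 as terminal oxidant) should stop at the aldehyde and leaves the aryl sulfonate and the arene untouched.

**Step 5**
Reactants: 3 (S)-1-[3-methoxy-4,5-bis(tosyloxy)phenyl]but-3-en-1-ol; 6 2-methoxy-4-(3-oxopropyl)phenyl 4-methylbenzenesulfonate
Product: 9 (2S,4R,6S)-6-[3-methoxy-4,5-bis(tosyloxy)phenyl]-2-{2-[3-methoxy-4-(tosyloxy)phenyl]ethyl}tetrahydro-2H-pyran-4-ol (all-cis), via oxocarbenium ion 7 (not isolated), via C4 trifluoroacetate ester 8 (not isolated)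
Conditions: 6 (1.3 equiv), CF3CO2H/CH2Cl2 (1:4), 0 °C → rt; concentrate; then K2CO3, MeOH, 0 °C
Reagents that add atoms: trifluoroacetic acid OC(=O)C(F)(F)F (supplies the oxygen at C4)
Why: The acid condenses alcohol 3 with aldehyde 6 to the (E)-oxocarbenium ion 7, whose terminal alkene carbon attacks the oxocarbenium carbon through a chair transition state to form the C2–C3 bond, and the resulting C4 cation is captured by trifluoroacetate to give 8, which K2CO3/MeOH unmasks to 9. The closest known reaction type is the trifluoroacetic acid-mediated Prins cyclization of homoallylic alcohols with aldehydes. The one ring formed, the tetrahydropyran, closes in a 6-endo-trig mode, endo with respect to both the C=O+ and the C=C unit. C2 is controlled by the existing C6 stereocenter, because the aryl group and the arylethyl chain both sit equatorial in the chair with the (E)-oxocarbenium geometry (2,6-cis), and C4 is set by equatorial attack of trifluoroacetate on the chair cation, which should give the all-cis (2S,4R,6S) isomer. The step needs ring closure to outrun 2-oxonia-Cope rearrangement, benzylic ionization at C6 and side-chain exchange, all of which would erode the enantiopurity; this is secured by the two sulfonate esters para and meta to the carbinol carbon (the remaining methoxy group is meta and cannot donate by resonance), which destabilise the benzylic cation and benzylic oxocarbenium ion, while the sulfonate on the aldehyde arene disfavours Friedel–Crafts capture of 7.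

**Step 6**
Reactants: 9 (2S,4R,6S)-tetrahydropyran-4-ol (all-cis)
Product: 10 (2S,4S,6S)-6-[3-methoxy-4,5-bis(tosyloxy)phenyl]-2-{2-[3-methoxy-4-(tosyloxy)phenyl]ethyl}tetrahydro-2H-pyran-4-yl benzoate
Conditions: PhCO2H, PPh3, DIAD, THF, 0 °C → rt
Reagents that add atoms: benzoic acid OC(=O)c1ccccc1
Why: Mitsunobu reaction, in which benzoate displaces the alkoxyphosphonium group of the unhindered equatorial alcohol with inversion, so the C4 oxygen becomes axial (4R → 4S) as the target requires.

**Step 7**
Reactants: 10 (2S,4S,6S)-benzoate tris-tosylate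
Product: 11 (2S,4S,6S)-6-(3,4-dihydroxy-5-methoxyphenyl)-2-[2-(4-hydroxy-3-methoxyphenyl)ethyl]tetrahydro-2H-pyran-4-ol (target)
Conditions: KOH (excess), t-BuOH/H2O (degassed), 80 °C, argon; then aq. HCl to pH 3–4
Reagents that add atoms: none
Why: Saponification of the benzoate and alkaline hydrolysis of the three aryl sulfonates by hydroxide attack at sulfur (S–O cleavage) should release the alcohol and the phenols without touching a stereocenter; exclusion of air protects the catecholate, and the non-nucleophilic alcohol cosolvent avoids forming an alkylating sulfonate ester.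

**Compound list**
1 | 5-hydroxyvanillin (3,4-dihydroxy-5-methoxybenzaldehyde) | COc1cc(C=O)cc(O)c1O | starting material
2 | 3-methoxy-4,5-bis(tosyloxy)benzaldehyde | COc1cc(C=O)cc(OS(=O)(=O)c2ccc(C)cc2)c1OS(=O)(=O)c1ccc(C)cc1 | intermediate
3 | (S)-1-[3-methoxy-4,5-bis(tosyloxy)phenyl]but-3-en-1-ol | C=CC[C@@H](c1cc(OC)c(OS(=O)(=O)c2ccc(C)cc2)c(OS(=O)(=O)c2ccc(C)cc2)c1)O | intermediate
4 | dihydroconiferyl alcohol (3-(4-hydroxy-3-methoxyphenyl)propan-1-ol) | COc1cc(CCCO)ccc1O | starting material
5 | 4-(3-hydroxypropyl)-2-methoxyphenyl 4-methylbenzenesulfonate | COc1cc(CCCO)ccc1OS(=O)(=O)c1ccc(C)cc1 | intermediate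
6 | 2-methoxy-4-(3-oxopropyl)phenyl 4-methylbenzenesulfonate | COc1cc(CCC=O)ccc1OS(=O)(=O)c1ccc(C)cc1 | intermediate
7 | (E)-oxocarbenium ion from 3 and 6 (trifluoroacetate counter-ion) | C=CC[C@@H](c1cc(OC)c(OS(=O)(=O)c2ccc(C)cc2)c(OS(=O)(=O)c2ccc(C)cc2)c1)/[O+]=C/CCc1ccc(OS(=O)(=O)c2ccc(C)cc2)c(OC)c1.[O-]C(=O)C(F)(F)F | intermediate
8 | (2S,4R,6S)-6-[3-methoxy-4,5-bis(tosyloxy)phenyl]-2-{2-[3-methoxy-4-(tosyloxy)phenyl]ethyl}tetrahydro-2H-pyran-4-yl trifluoroacetate | COc1cc(CC[C@H]2C[C@@H](OC(=O)C(F)(F)F)C[C@@H](c3cc(OS(=O)(=O)c4ccc(C)cc4)c(OS(=O)(=O)c4ccc(C)cc4)c(OC)c3)O2)ccc1OS(=O)(=O)c1ccc(C)cc1 | intermediate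
9 | (2S,4R,6S)-6-[3-methoxy-4,5-bis(tosyloxy)phenyl]-2-{2-[3-methoxy-4-(tosyloxy)phenyl]ethyl}tetrahydro-2H-pyran-4-ol (all-cis) | COc1cc(CC[C@H]2C[C@@H](O)C[C@@H](c3cc(OS(=O)(=O)c4ccc(C)cc4)c(OS(=O)(=O)c4ccc(C)cc4)c(OC)c3)O2)ccc1OS(=O)(=O)c1ccc(C)cc1 | intermediate
10 | (2S,4S,6S)-6-[3-methoxy-4,5-bis(tosyloxy)phenyl]-2-{2-[3-methoxy-4-(tosyloxy)phenyl]ethyl}tetrahydro-2H-pyran-4-yl benzoate | COc1cc(CC[C@H]2C[C@H](OC(=O)c3ccccc3)C[C@@H](c3cc(OS(=O)(=O)c4ccc(C)cc4)c(OS(=O)(=O)c4ccc(C)cc4)c(OC)c3)O2)ccc1OS(=O)(=O)c1ccc(C)cc1 | intermediate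
11 | (2S,4S,6S)-6-(3,4-dihydroxy-5-methoxyphenyl)-2-[2-(4-hydroxy-3-methoxyphenyl)ethyl]tetrahydro-2H-pyran-4-ol | COc1cc(CC[C@H]2C[C@H](O)C[C@@H](c3cc(O)c(O)c(OC)c3)O2)ccc1O | target

**Count and risks**
Total step count: 7. Longest linear sequence: 5 steps (steps 1, 2, 5, 6, 7).

Steps most likely to fail:

1. Step 5 (Prins cyclization). The risk is erosion of enantiopurity and scrambling of the side chains through reversible 2-oxonia-Cope rearrangement and allyl transfer while the oxocarbenium ion equilibrates with free aldehyde, alcohol and water. The fallback sets out from 5 and 3 and comes back to the route at 9. It builds the acetal carbon into the substrate first and ionises it under anhydrous conditions, so that no free aldehyde or water is present. Alcohol 5 would be oxidised (TEMPO cat., PhI(OAc)2, MeCN/H2O) to 3-[3-methoxy-4-(tosyloxy)phenyl]propanoic acid F1. F1 would be esterified with 3 (DCC, DMAP, CH2Cl2) to the homoallylic ester F2. Reductive acetylation (i-Bu2AlH, CH2Cl2, −78 °C; then Ac2O, pyridine, DMAP) would give the α-acetoxy ether F3 as a mixture of acetal epimers. Ionisation with BF3·OEt2 and AcOH in hexane/CH2Cl2 at 0 °C should cyclise F3 to the all-cis 4-acetate F4, and K2CO3/MeOH would then give 9.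

2. Step 7 (global deprotection). The risk is incomplete cleavage of the second sulfonate on the catechol ring, because the first-formed phenoxide slows hydroxide attack at the neighbouring sulfur, together with air oxidation of the catecholate in hot alkali. The fallback sets out from 10 and comes back at 11. It changes the cleavage from nucleophilic hydrolysis to electron transfer: Mg turnings in MeOH at rt with sonication should cleave the three S–O bonds reductively, and the magnesium methoxide formed should remove the benzoate by transesterification. No new isolated compound is made.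

3. Step 6 (Mitsunobu inversion). The risk is elimination of the activated alkoxyphosphonium intermediate to a dihydropyran, or incomplete inversion. The fallback sets out from 9 and comes back at 11. It replaces substitution by an oxidation–reduction sequence. Dess–Martin periodinane (NaHCO3, CH2Cl2) would give the 2,6-cis-tetrahydropyran-4-one F5. LiB(s-Bu)3H (THF, −78 °C) should deliver hydride from the equatorial side to give the axial alcohol tris-tosylate F6. The KOH conditions of step 7 would then convert F6 into 11.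

**Further compounds**
F1 | step 5 | 3-[3-methoxy-4-(tosyloxy)phenyl]propanoic acid | COc1cc(CCC(=O)O)ccc1OS(=O)(=O)c1ccc(C)cc1
F2 | step 5 | (S)-1-[3-methoxy-4,5-bis(tosyloxy)phenyl]but-3-en-1-yl 3-[3-methoxy-4-(tosyloxy)phenyl]propanoate | C=CC[C@@H](c1cc(OC)c(OS(=O)(=O)c2ccc(C)cc2)c(OS(=O)(=O)c2ccc(C)cc2)c1)OC(=O)CCc1ccc(OS(=O)(=O)c2ccc(C)cc2)c(OC)c1
F3 | step 5 | α-acetoxy ether: 1-{[(S)-1-[3-methoxy-4,5-bis(tosyloxy)phenyl]but-3-en-1-yl]oxy}-3-[3-methoxy-4-(tosyloxy)phenyl]propyl acetate (both acetal epimers) | C=CC[C@@H](c1cc(OC)c(OS(=O)(=O)c2ccc(C)cc2)c(OS(=O)(=O)c2ccc(C)cc2)c1)OC(OC(C)=O)CCc1ccc(OS(=O)(=O)c2ccc(C)cc2)c(OC)c1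
F4 | step 5 | (2S,4R,6S)-6-[3-methoxy-4,5-bis(tosyloxy)phenyl]-2-{2-[3-methoxy-4-(tosyloxy)phenyl]ethyl}tetrahydro-2H-pyran-4-yl acetate (all-cis) | COc1cc(CC[C@H]2C[C@@H](OC(C)=O)C[C@@H](c3cc(OS(=O)(=O)c4ccc(C)cc4)c(OS(=O)(=O)c4ccc(C)cc4)c(OC)c3)O2)ccc1OS(=O)(=O)c1ccc(C)cc1
F5 | step 6 | (2S,6S)-6-[3-methoxy-4,5-bis(tosyloxy)phenyl]-2-{2-[3-methoxy-4-(tosyloxy)phenyl]ethyl}tetrahydro-4H-pyran-4-one | COc1cc(CC[C@H]2CC(=O)C[C@@H](c3cc(OS(=O)(=O)c4ccc(C)cc4)c(OS(=O)(=O)c4ccc(C)cc4)c(OC)c3)O2)ccc1OS(=O)(=O)c1ccc(C)cc1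
F6 | step 6 | (2S,4S,6S)-6-[3-methoxy-4,5-bis(tosyloxy)phenyl]-2-{2-[3-methoxy-4-(tosyloxy)phenyl]ethyl}tetrahydro-2H-pyran-4-ol (axial alcohol) | COc1cc(CC[C@H]2C[C@H](O)C[C@@H](c3cc(OS(=O)(=O)c4ccc(C)cc4)c(OS(=O)(=O)c4ccc(C)cc4)c(OC)c3)O2)ccc1OS(=O)(=O)c1ccc(C)cc1
F0 | step 7 | none | none
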